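A direct plan would build both catechol rings from acyclic material and brominate at the very end.
It would make the bis-diene bis(2-methylidenebut-3-en-1-yl) ether A1 by a Williamson/Kumada sequence, add vinylene carbonate A2 twice in a thermal Diels–Alder reaction to give the bis-carbonate A3, and, after methanolysis and a Swern-type oxidation with aromatisation, reach bis(3,4-dihydroxybenzyl) ether A4. A sixfold bromination would then give the target.
Weak point 1, the five-step construction of A4: a long linear run-up to two plain catechol rings that can be bought with the benzylic carbon already attached. Four stereocentres would be made only to be erased, and the carbonate and redox steps build nothing.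
Weak point 2, the twofold Diels–Alder reaction of A1 near 175 °C: a volatile 2-substituted diene that polymerises readily would have to react at both ends with a sluggish dienophile.
Weak point 3, the final sixfold bromination of unprotected A4: six substitutions would have to go to completion on the most fragile compound of the plan. Its p-hydroxybenzyl ether invites ipso attack at the ring carbon para to the hydroxyl, oxidation to o-quinones and quinone methide cleavage by HBr.

**Retrosynthetic overview** (numbering: C1 carries the benzylic carbon C7; Br at C2, C3, C6; OH at C4, C5; primes for the second ring)
The target is cut at the central C7–O–C7′ bridge into two identical molecules of 2,3,6-tribromo-4,5-dihydroxybenzyl alcohol 4, copying the presumed biogenesis: C7 stands para to the free C4 hydroxyl, so 4 ionises to the p-quinone methide 5, which a second molecule of 4 captures at oxygen.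
Because C2, C3 and C6 carry bromine and C4 and C5 carry oxygen, no ring C–H is left for C-benzylation; this is what makes an unprotected dimerisation defensible for this structure.
No ring is built: both arenes come from commercial 3,4-dihydroxybenzaldehyde, whose formyl carbon becomes C7, so there is no de novo arene synthesis, no cycloaddition and no stereocentre to erase.
All bromines are installed first, on the formyl-deactivated monomer; the labile ether is made last and never meets an electrophilic brominating agent.

Key step: step 3

Remark: the target is achiral, so no stereocentre has to be set in any step; 1 and 2 are taken as commercial.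

Step 1
Reactants: 1 3,4-dihydroxybenzaldehyde (protocatechualdehyde); 2 bromine
Product: 3 2,3,6-tribromo-4,5-dihydroxybenzaldehyde
Conditions: Br2 (3.3 equiv), AcOH, rt → 60 °C; aq. Na2S2O3, precipitation from water
Reagents that add atoms: bromine (2), BrBr
Why: Threefold electrophilic aromatic bromination should fill every open ring position (one ortho to the hydroxyl para to the formyl group, the other two ortho and para to the second hydroxyl), so no regiochemical choice arises, while the formyl group makes the catechol harder to oxidise and cannot ionise to a quinone methide; the closest analogy is the exhaustive bromination of catechol to tetrabromocatechol in acetic acid.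

Step 2
Reactants: 3 2,3,6-tribromo-4,5-dihydroxybenzaldehyde
Product: 4 2,3,6-tribromo-4,5-dihydroxybenzyl alcohol
Conditions: NaBH4 (1.5 equiv), THF–H2O (4:1), 0 °C; 1 M HCl to pH 4 at 0 °C, EtOAc; no alcoholic solvents
Reagents that add atoms: none
Why: Borohydride reduction of the aldehyde to the primary alcohol, as in the standard reduction of hydroxybenzaldehydes to hydroxybenzyl alcohols; the aryl bromides are inert, the small hydride should reach the carbonyl between the two ortho bromines, and a cold alcohol-free work-up at pH 4 should avoid premature ionisation of the p-hydroxybenzyl alcohol.

Step 3
Reactants: 4 2,3,6-tribromo-4,5-dihydroxybenzyl alcohol (two molecules)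
Product: 6 bis(2,3,6-tribromo-4,5-dihydroxybenzyl) ether, via p-quinone methide 5 (not isolated)
Conditions: TsOH·H2O (5 mol%), MeNO2 (0.5 M), powdered 3 Å molecular sieves, 45 °C, Ar, dark; filter, pH 5 buffer wash, crystallisation without alcohols
Reagents that add atoms: none
Why: Protonation of the benzylic hydroxyl of 4 and loss of water, assisted by the C4 hydroxyl para to C1, should give the p-quinone methide 5 (or its O-protonated form, the p-hydroxybenzyl cation), and the primary hydroxyl of a second molecule of 4 should add to its exocyclic CH2 in a 1,6-conjugate addition that restores the arene and forms the C7–O–C7′ bridge. The closest known reaction type is the thermal or acid-catalysed self-etherification of ring-blocked 4-hydroxybenzyl alcohols to bis(4-hydroxybenzyl) ethers, together with the ready solvolytic etherification of brominated hydroxybenzyl alcohols in alcohol solvents. No ring is closed and no stereocentre is formed; the product is achiral. The selectivity needed is O-alkylation by the alkyl hydroxyl in preference to C-benzylation, to O-alkylation of the phenols and to ipso attack: C-benzylation is excluded because every ring carbon is substituted (Br at C2, C3, C6; O at C4, C5), the phenolic hydroxyls are acidic, bromine-flanked and poorly nucleophilic, and any aryl benzyl ether that forms should re-ionise under the reversible conditions and funnel to the more stable dialkyl ether. The sieves take up the water and the high concentration favours the bimolecular capture, so the equilibrium should lie on the side of 6.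

**Compound list**

1 | 3,4-dihydroxybenzaldehyde (protocatechualdehyde) | O=Cc1ccc(O)c(O)c1 | starting material
2 | bromine | BrBr | starting material
3 | 2,3,6-tribromo-4,5-dihydroxybenzaldehyde | O=Cc1c(Br)c(Br)c(O)c(O)c1Br | intermediate
4 | 2,3,6-tribromo-4,5-dihydroxybenzyl alcohol, 3,4,6-tribromo-5-(hydroxymethyl)benzene-1,2-diol | OCc1c(Br)c(Br)c(O)c(O)c1Br | intermediate
5 | 2,3,5-tribromo-6-hydroxy-4-methylidenecyclohexa-2,5-dien-1-one (p-quinone methide; formed in the flask in step 3, not isolated) | C=C1C(Br)=C(Br)C(=O)C(O)=C1Br | intermediate
6 | bis(2,3,6-tribromo-4,5-dihydroxybenzyl) ether, 5,5'-[oxybis(methylene)]bis(3,4,6-tribromobenzene-1,2-diol); achiral | Oc1c(O)c(Br)c(COCc2c(Br)c(O)c(O)c(Br)c2Br)c(Br)c1Br | target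

**Step count and risks**

Total step count: 3. Longest linear sequence: 3 steps (1 → 3 → 4 → 6).

Steps most likely to fail:

Step 3 (key step). The reversible ionisation may stall at an equilibrium mixture, or the quinone methide may be captured by phenolic hydroxyls and grow into oligomeric aryl benzyl ethers. The fallback sets out from 4 and returns to the route at 6. Half of 4 would be treated with HBr (33% in AcOH, rt) to give 2,3,6-tribromo-4,5-dihydroxybenzyl bromide F1, used crude. F1 and the other half of 4 (1:1) would then be warmed in 1,2-dichloroethane at 50 °C under a stream of argon that carries off HBr. This replaces the thermodynamic dehydration by a cross-coupling of an electrophilic and a nucleophilic monomer, in which the quinone methide forms from the far better leaving group and no water competes; solvolysis of p-hydroxybenzyl bromides by alcohols is classical chemistry.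

Step 1. The third substitution at the hindered position between the formyl group and a hydroxyl may lag, while ipso attack at the formyl-bearing carbon para to a hydroxyl or oxidation of the free catechol consumes material. The fallback sets out from bromine 2, with commercial vanillin F2 in place of 1, and returns to the route at 3. Vanillin F2 would be tribrominated (Br2, 3.3 equiv, Fe powder 5 mol% giving FeBr3 in the flask, AcOH, 70 °C) to 2,3,6-tribromo-4-hydroxy-5-methoxybenzaldehyde F3; one hydroxyl masked as its methyl ether makes the ring harder to oxidise, and the Lewis acid drives the last substitution. Demethylation with BBr3 (CH2Cl2, −78 °C → rt, aqueous work-up) would then give 3.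

Step 2. Under the basic hydride conditions the phenoxide para to the new CH2OH may expel hydroxide, and borohydride would reduce the resulting quinone methide on to the methylarene (over-reduction); catechol borate complexes may also hold back product. The fallback sets out from 3 and returns to the route at 4. Both phenols would be acetylated (Ac2O, pyridine, DMAP cat., CH2Cl2) to 3,4,6-tribromo-5-formyl-1,2-phenylene diacetate F4, so that no phenoxide can form. Reduction (NaBH4, THF–H2O, 0 °C, AcOH quench) would give 3,4,6-tribromo-5-(hydroxymethyl)-1,2-phenylene diacetate F5, and hydrazinolysis of the aryl acetates (N2H4·H2O, THF, 0 °C, then dilute HCl to pH 4) would release 4.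

**Further compounds**

F1 | step 3 | 2,3,6-tribromo-4,5-dihydroxybenzyl bromide, 3,4,6-tribromo-5-(bromomethyl)benzene-1,2-diol | BrCc1c(Br)c(Br)c(O)c(O)c1Br
F2 | step 1 | vanillin, 4-hydroxy-3-methoxybenzaldehyde (commercial) | COc1cc(C=O)ccc1O
F3 | step 1 | 2,3,6-tribromo-4-hydroxy-5-methoxybenzaldehyde | COc1c(O)c(Br)c(Br)c(C=O)c1Br
F4 | step 2 | 3,4,6-tribromo-5-formyl-1,2-phenylene diacetate | CC(=O)Oc1c(Br)c(Br)c(C=O)c(Br)c1OC(C)=O
F5 | step 2 | 3,4,6-tribromo-5-(hydroxymethyl)-1,2-phenylene diacetate | CC(=O)Oc1c(Br)c(Br)c(CO)c(Br)c1OC(C)=O
A1 | direct plan | bis(2-methylidenebut-3-en-1-yl) ether | C=CC(=C)COCC(=C)C=C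
A2 | direct plan | vinylene carbonate (1,3-dioxol-2-one) | O=C1OC=CO1
A3 | direct plan | 5,5'-[oxybis(methylene)]bis(cis-3a,4,7,7a-tetrahydro-1,3-benzodioxol-2-one), cis ring fusions, meso form drawn | O=C1O[C@H]2CC=C(COCC3=CC[C@H]4OC(=O)O[C@H]4C3)C[C@H]2O1
A4 | direct plan | bis(3,4-dihydroxybenzyl) ether | Oc1ccc(COCc2ccc(O)c(O)c2)cc1O
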